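**Plan**

- Retrosynthetic cuts, in order: both aryl O–MOM bonds; the O1–C8a aryl ether bond and the C4–C4a acyl–aryl bond of ring C together; the lactone O–C(acyl) bond; C2–H (ketone reduction); C2–C3; the C5'–prenyl bond; the O–MOM and O–Me bonds of ring B.
- Enabling feature: in ring A the adjacent carbons C4a and C8a carry the C4 acyl carbon and O1. Ring A can therefore enter as a 2-fluoroaryllithium (C4a nucleophile, C8a electrophile, a regiodefined aryne equivalent) that inserts into the O1–C4 acyl bond of a four-membered lactone holding O1, C2, C3 and C4.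
- Forward order: the ring B aldehyde is methylated, MOM-protected, prenylated, homologated to the β-keto ester, reduced and closed to the β-lactone (temporary ring). Ring C then forms on ring A in the key step: strain release drives the C–C bond, and the ortho ketone so created activates the C–F carbon for the C–O bond. Fluorine leaves there; the MOM groups go last.
- Stereochemistry: the only stereocentre, C2 (S), is set by asymmetric transfer hydrogenation of the aryl ketone. It is carried with retention through lactonisation (carboxyl activation) and the annulation (no bond to C2 broken). Once ring C exists only acidic or neutral conditions are used, to avoid base-induced ring opening to the chalcone.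

Key step: step 9

**Route**

Step 1
Reactants: 1 3-bromo-4,5-dihydroxybenzaldehyde
Product: 2 3-bromo-5-hydroxy-4-methoxybenzaldehyde
Conditions: MeI (1.05 equiv), Li2CO3 (1.1 equiv), DMF, 40 °C
Reagents that add atoms: iodomethane CI
Why: The 4-OH, para to the formyl group and ortho to bromine, is the more acidic phenol, so one equivalent of weak base should give its phenoxide selectively and Williamson O-methylation (SN2 on MeI) should occur there.

Step 2
Reactants: 2 3-bromo-5-hydroxy-4-methoxybenzaldehyde
Product: 3 3-bromo-4-methoxy-5-(methoxymethoxy)benzaldehyde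
Conditions: MOMCl, i-Pr2NEt, CH2Cl2, 0 °C → rt
Reagents that add atoms: chloromethyl methyl ether COCCl
Why: O-alkylation of the remaining phenol with MOMCl under amine base gives an acetal that is stable to the organometallic and basic steps ahead and is removable by acid at the end.

Step 3
Reactants: 3 3-bromo-4-methoxy-5-(methoxymethoxy)benzaldehyde
Product: 4 4-methoxy-3-(methoxymethoxy)-5-(3-methylbut-2-en-1-yl)benzaldehyde
Conditions: tributyl(3-methylbut-2-en-1-yl)stannane, Pd(PPh3)4 (5 mol%), DMF, 90 °C
Reagents that add atoms: tributyl(3-methylbut-2-en-1-yl)stannane CCCC[Sn](CCCC)(CCCC)CC=C(C)C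
Why: Stille coupling, in which oxidative addition of zerovalent palladium into the aryl–Br bond, transmetalation and reductive elimination at the less hindered CH2 terminus should give the linear prenyl arene while the aldehyde and the MOM ether stay inert.

Step 4
Reactants: 4 4-methoxy-3-(methoxymethoxy)-5-(3-methylbut-2-en-1-yl)benzaldehyde
Product: 5 ethyl 3-[4-methoxy-3-(methoxymethoxy)-5-(3-methylbut-2-en-1-yl)phenyl]-3-oxopropanoate
Conditions: ethyl diazoacetate, SnCl2 (10 mol%), CH2Cl2, rt
Reagents that add atoms: ethyl diazoacetate CCOC(=O)C=[N+]=[N-]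
Why: Roskamp reaction, in which the SnCl2-activated aldehyde is attacked by the diazo carbon and a 1,2-hydride shift with loss of N2 gives the β-keto ester directly; no metal carbenoid is involved, so the prenyl alkene should be untouched.

Step 5
Reactants: 5 ethyl 3-[4-methoxy-3-(methoxymethoxy)-5-(3-methylbut-2-en-1-yl)phenyl]-3-oxopropanoate
Product: 6 ethyl (3S)-3-hydroxy-3-[4-methoxy-3-(methoxymethoxy)-5-(3-methylbut-2-en-1-yl)phenyl]propanoate
Conditions: RuCl(p-cymene)[(S,S)-TsDPEN] (1 mol%), HCO2H/Et3N (5:2), EtOAc, 35 °C
Reagents that add atoms: none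
Why: Noyori–Ikariya asymmetric transfer hydrogenation, in which the (S,S)-TsDPEN ruthenium hydride delivers hydride to the ketone face fixed by the aryl CH–π contact with the p-cymene ligand, which for aryl ketones should give the (S)-carbinol (the future C2) while the isolated trisubstituted alkene is not reduced.

Step 6
Reactants: 6 ethyl (3S)-3-hydroxy-3-[4-methoxy-3-(methoxymethoxy)-5-(3-methylbut-2-en-1-yl)phenyl]propanoate
Product: 7 (3S)-3-hydroxy-3-[4-methoxy-3-(methoxymethoxy)-5-(3-methylbut-2-en-1-yl)phenyl]propanoic acid
Conditions: LiOH·H2O, THF/H2O, 0 °C → rt; then 1 M HCl, 0 °C, to pH 3–4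
Reagents that add atoms: lithium hydroxide [Li+].[OH-]
Why: Ester saponification (BAc2) at low temperature, followed by brief cold acidification, should leave the MOM ethers in place and avoid dehydration of the benzylic β-hydroxy acid.

Step 7
Reactants: 7 (3S)-3-hydroxy-3-[4-methoxy-3-(methoxymethoxy)-5-(3-methylbut-2-en-1-yl)phenyl]propanoic acid
Product: 9 (4S)-4-[4-methoxy-3-(methoxymethoxy)-5-(3-methylbut-2-en-1-yl)phenyl]oxetan-2-one, via mixed carboxylic–benzenesulfonic anhydride 8 (not isolated)
Conditions: PhSO2Cl (2 equiv), pyridine, 0 °C
Reagents that add atoms: none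
Why: β-Lactonisation by carboxyl activation, in which the carboxylate is sulfonylated faster than the hindered secondary alcohol and the hydroxyl then closes onto the mixed anhydride (4-exo-trig), so no bond to the stereocentre is broken and the (S) configuration should be retained; the 4-OMe group, twisted out of conjugation by its two ortho neighbours, should not make the benzylic C–O bond unusually labile.

Step 8
Reactants: 10 4-bromo-3-fluorophenol
Product: 11 1-bromo-2-fluoro-4-(methoxymethoxy)benzene
Conditions: MOMCl, i-Pr2NEt, CH2Cl2, 0 °C → rt
Reagents that add atoms: chloromethyl methyl ether COCCl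
Why: O-alkylation of the phenol with MOMCl gives the ring A partner with bromine at the future C4a, fluorine at the future C8a and the protected oxygen at the future C7.

Step 9
Reactants: 9 (4S)-4-[4-methoxy-3-(methoxymethoxy)-5-(3-methylbut-2-en-1-yl)phenyl]oxetan-2-one; 11 1-bromo-2-fluoro-4-(methoxymethoxy)benzene
Product: 15 (2S)-7-(methoxymethoxy)-2-[4-methoxy-3-(methoxymethoxy)-5-(3-methylbut-2-en-1-yl)phenyl]-2,3-dihydro-4H-chromen-4-one, via aryllithium 12 (not isolated), via lithium oxetan-2-olate adduct 13 (not isolated), via lithium aldolate 14 (not isolated)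
Conditions: 11, n-BuLi (1.0 equiv), THF, −78 °C; slow transfer into 9 (1.0 equiv), THF, −78 °C; DMPU, −78 → 0 °C; AcOH, −20 °C
Reagents that add atoms: none
Why: Proposed new method: bromine–lithium exchange turns 11 into aryllithium 12, which adds as a hard C4a nucleophile to the strained lactone carbonyl of 9 to give adduct 13; release of four-ring strain opens 13 by acyl–oxygen cleavage to the lithium aldolate 14 (C4–C4a bond), and its alkoxide O1 then displaces the fluoride at C8a, now activated by the ortho ketone just formed, by addition–elimination (O1–C8a bond). The closest known reaction types are the acyl–oxygen opening of β-lactones by organolithium reagents to β-hydroxy ketones and the base-induced SNAr closure of 3-hydroxy-1-(2-fluoroaryl) ketones to chroman-4-ones; merged in one flask they amount to a regiodefined aryne insertion into the O–C(acyl) bond. Ring C closes as a six-membered ring by intramolecular SNAr through a Meisenheimer adduct, formally 6-endo-trig with respect to the C4a=C8a bond that relays the charge to the C4 carbonyl, while the four-membered ring is opened and not retained. No new stereocentre is formed: C2 is carried over from 9 with retention because only the acyl C–O bond is broken and O1 and C2 stay bonded throughout. The step needs regiocontrol on ring A, fixed by the positions of Br (to Li) and F in 11; acyl instead of alkyl C–O attack, secured by the hard aryllithium at −78 °C; and mono-addition, secured by slow inverse addition of 12 to 9 and by the electron-rich, chelated keto-alkoxide being less electrophilic than the lactone. DMPU and the precipitation of LiF should speed the SNAr at or below 0 °C so that it outruns retro-aldol or E1cB loss of water at the stage of 14, and the cold AcOH quench leaves no base in contact with the enolisable flavanone.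

Step 10
Reactants: 15 (2S)-7-(methoxymethoxy)-2-[4-methoxy-3-(methoxymethoxy)-5-(3-methylbut-2-en-1-yl)phenyl]-2,3-dihydro-4H-chromen-4-one
Product: 16 erylatissin C, (2S)-7-hydroxy-2-[3-hydroxy-4-methoxy-5-(3-methylbut-2-en-1-yl)phenyl]-2,3-dihydro-4H-chromen-4-one
Conditions: HCl (1.25 M in MeOH), MeOH/CH2Cl2, 0 °C → rt
Reagents that add atoms: none
Why: Acid-catalysed acetal methanolysis should remove both aryl MOM ethers; acidic conditions avoid the base-induced E1cB ring opening to the 2'-hydroxychalcone that would racemise C2, and the prenyl group, which has no free ortho hydroxyl, should not cyclise under these mild conditions.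

**Compound list**

1 | 3-bromo-4,5-dihydroxybenzaldehyde | O=Cc1cc(O)c(O)c(Br)c1 | starting material
2 | 3-bromo-5-hydroxy-4-methoxybenzaldehyde | O=Cc1cc(O)c(OC)c(Br)c1 | intermediate
3 | 3-bromo-4-methoxy-5-(methoxymethoxy)benzaldehyde | O=Cc1cc(OCOC)c(OC)c(Br)c1 | intermediate
4 | 4-methoxy-3-(methoxymethoxy)-5-(3-methylbut-2-en-1-yl)benzaldehyde | O=Cc1cc(OCOC)c(OC)c(CC=C(C)C)c1 | intermediate
5 | ethyl 3-[4-methoxy-3-(methoxymethoxy)-5-(3-methylbut-2-en-1-yl)phenyl]-3-oxopropanoate | CCOC(=O)CC(=O)c1cc(OCOC)c(OC)c(CC=C(C)C)c1 | intermediate
6 | ethyl (3S)-3-hydroxy-3-[4-methoxy-3-(methoxymethoxy)-5-(3-methylbut-2-en-1-yl)phenyl]propanoate | CCOC(=O)C[C@H](O)c1cc(OCOC)c(OC)c(CC=C(C)C)c1 | intermediate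
7 | (3S)-3-hydroxy-3-[4-methoxy-3-(methoxymethoxy)-5-(3-methylbut-2-en-1-yl)phenyl]propanoic acid | OC(=O)C[C@H](O)c1cc(OCOC)c(OC)c(CC=C(C)C)c1 | intermediate
8 | benzenesulfonic (3S)-3-hydroxy-3-[4-methoxy-3-(methoxymethoxy)-5-(3-methylbut-2-en-1-yl)phenyl]propanoic anhydride (formed in the flask) | O=C(C[C@H](O)c1cc(OCOC)c(OC)c(CC=C(C)C)c1)OS(=O)(=O)c1ccccc1 | intermediate
9 | (4S)-4-[4-methoxy-3-(methoxymethoxy)-5-(3-methylbut-2-en-1-yl)phenyl]oxetan-2-one | O=C1C[C@@H](c2cc(OCOC)c(OC)c(CC=C(C)C)c2)O1 | intermediate
10 | 4-bromo-3-fluorophenol | Oc1ccc(Br)c(F)c1 | starting material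
11 | 1-bromo-2-fluoro-4-(methoxymethoxy)benzene | COCOc1ccc(Br)c(F)c1 | intermediate
12 | [2-fluoro-4-(methoxymethoxy)phenyl]lithium (formed in the flask) | COCOc1ccc([Li])c(F)c1 | intermediate
13 | lithium (4S)-2-[2-fluoro-4-(methoxymethoxy)phenyl]-4-[4-methoxy-3-(methoxymethoxy)-5-(3-methylbut-2-en-1-yl)phenyl]oxetan-2-olate, both configurations at C2 of the oxetane (formed in the flask) | [Li+].[O-]C1(c2ccc(OCOC)cc2F)C[C@@H](c2cc(OCOC)c(OC)c(CC=C(C)C)c2)O1 | intermediate
14 | lithium (1S)-3-[2-fluoro-4-(methoxymethoxy)phenyl]-1-[4-methoxy-3-(methoxymethoxy)-5-(3-methylbut-2-en-1-yl)phenyl]-3-oxopropan-1-olate (formed in the flask) | [Li+].[O-][C@@H](CC(=O)c1ccc(OCOC)cc1F)c1cc(OCOC)c(OC)c(CC=C(C)C)c1 | intermediate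
15 | (2S)-7-(methoxymethoxy)-2-[4-methoxy-3-(methoxymethoxy)-5-(3-methylbut-2-en-1-yl)phenyl]-2,3-dihydro-4H-chromen-4-one | COCOc1ccc2C(=O)C[C@@H](c3cc(OCOC)c(OC)c(CC=C(C)C)c3)Oc2c1 | intermediate
16 | erylatissin C, (2S)-7-hydroxy-2-[3-hydroxy-4-methoxy-5-(3-methylbut-2-en-1-yl)phenyl]-2,3-dihydro-4H-chromen-4-one | COc1c(O)cc([C@@H]2CC(=O)c3ccc(O)cc3O2)cc1CC=C(C)C | target

**Step count**

Total steps: 10. Longest linear sequence: 9 steps (steps 1 to 7, then 9 and 10); step 8 is the one-step side branch.

**Steps most likely to fail**

Step 9 (proposed new method). What may go wrong: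
- a second addition of the aryllithium to the ketone as the four-ring adduct collapses;
- retro-aldol cleavage or E1cB dehydration of the aldolate before the SNAr closes, which would erode the enantiomeric purity or divert material;
- an SNAr that is too slow at the temperatures that keep the aldolate intact.

The fallback uses known chemistry, sets out from 9 and comes back at 15. Lactone 9 is opened at its acyl carbon with the magnesium amide made from MeNH(OMe)·HCl and i-PrMgCl (THF, −20 °C) to give the Weinreb amide F1. F1 is treated at −78 °C in THF with aryllithium 12 (2.2 equiv, made from 11 as in step 9; the first equivalent serves as base), then quenched with aqueous NH4Cl. This Weinreb ketone synthesis passes through a stable chelated adduct that excludes over-addition and should give the β-hydroxy 2-fluoroaryl ketone F2, which is isolated. F2 is then closed to 15 by intramolecular SNAr under separately tuned mild base (Cs2CO3, DMF, 0 °C → rt).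

Step 7. What may go wrong:
- sulfonylation of the benzylic hydroxyl in competition with the carboxyl group, which leads to ring closure with inversion or to decarboxylative elimination;
- ionisation of the benzylic C–O bond of the product during isolation.

The fallback sets out from 4 and comes back at 9; it changes the approach to a catalytic asymmetric ketene–aldehyde [2+2] cycloaddition and replaces steps 4 to 7. Acetyl chloride and i-Pr2NEt generate ketene F3 in the flask. An O-trimethylsilyl cinchona alkaloid (O-trimethylsilylquinidine or its quinine pseudoenantiomer, whichever a test reaction shows to give the (S) sense) with LiClO4 in CH2Cl2/Et2O at −78 °C should add it to aldehyde 4 to give 9 directly under non-acidic, low-temperature conditions.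

Step 3. What may go wrong:
- transfer of the prenyl group through its tertiary terminus (reverse-prenyl connectivity);
- double-bond migration at the allyl–palladium stage.

The fallback sets out from 3 and comes back at 4. Stille coupling of 3 with allyltributylstannane (Pd(PPh3)4, toluene, 100 °C), in which both allyl termini are equivalent, should give the 3-allyl aldehyde F4. Olefin cross-metathesis of F4 with excess 2-methyl-2-butene (second-generation Grubbs catalyst RuCl2(=CHPh)(PCy3)(H2IMes), CH2Cl2, 40 °C) should then give 4.

Further compounds
F1 | step 9 | (3S)-3-hydroxy-N-methoxy-N-methyl-3-[4-methoxy-3-(methoxymethoxy)-5-(3-methylbut-2-en-1-yl)phenyl]propanamide | CON(C)C(=O)C[C@H](O)c1cc(OCOC)c(OC)c(CC=C(C)C)c1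
F2 | step 9 | (3S)-1-[2-fluoro-4-(methoxymethoxy)phenyl]-3-hydroxy-3-[4-methoxy-3-(methoxymethoxy)-5-(3-methylbut-2-en-1-yl)phenyl]propan-1-one | O=C(C[C@H](O)c1cc(OCOC)c(OC)c(CC=C(C)C)c1)c1ccc(OCOC)cc1F
F3 | step 7 | ketene (formed in the flask) | C=C=O
F4 | step 3 | 4-methoxy-3-(methoxymethoxy)-5-(prop-2-en-1-yl)benzaldehyde | O=Cc1cc(OCOC)c(OC)c(CC=C)c1
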